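**Retrosynthetic overview** (ring atoms: C1 = CH–OAc, C2 = C–OMe, C3, C4 = CH–OH, C5, C6 = C–CH2)
1. Target 12 ← lipase hydrolysis of the C4 acetate of triacetate 11 ← trans-diol 10 ← double 1,2-reduction of quinone 8; the ring stereocentres C1 and C4 are made last, on the dearomatized ring.
2. Quinone 7/8 ← oxidative dearomatization of dihydrobenzofuran 6 by tetravalent cerium, which opens the temporary O–C1 bond and hands the ring oxygen back to the side chain.
3. C6–CH2 bond (key): Pd/norbornene ortho-C–H alkylation/annulation of 1-iodo-2,4-dimethoxybenzene 5 with strained (R)-1,2-epoxytridecane 4. Enabling feature: the O–C1–C6–CH2–CH(O) array of the target is the five-membered ring of a 2-alkyl-2,3-dihydrobenzofuran, and the C2 methoxy group is the single ortho substituent this annulation needs.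
4. Rings: the carbocycle is bought as a benzene ring; the only ring formed is the temporary dihydrofuran (step 2), removed again in step 3.
5. Epoxide 4 ← (R)-epichlorohydrin 1 + decylmagnesium bromide 2.

Key step: step 2

Assumption (remark on the chemistry): the remote side-chain stereocentre is not expected to bias the facial course of the quinone reduction in step 5, so the (1S,4S) ring configuration is secured by separation of the two trans diastereomers there and by the stereopreference of the lipase in step 7.

Step 1
Reactants: 1 (R)-epichlorohydrin; 2 decylmagnesium bromide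
Product: 4 (R)-1,2-epoxytridecane, via (R)-1-chlorotridecan-2-ol 3 (not isolated)
Conditions: CuI (10 mol %), THF, −40 to 0 °C; then NaOH, H2O, rt
Reagents that add atoms: none
Why: Copper-catalysed Grignard opening of the epoxide at its terminal carbon, then intramolecular Williamson closure (3-exo-tet) of the chlorohydrin; no bond at the stereocentre is broken, so (R)-epichlorohydrin should give the (R)-epoxide.

Step 2
Reactants: 5 1-iodo-2,4-dimethoxybenzene; 4 (R)-1,2-epoxytridecane
Product: 6 (2R)-5,7-dimethoxy-2-undecyl-2,3-dihydrobenzofuran
Conditions: Pd(OAc)2 (5 mol %), XPhos (10 mol %), potassium 5-norbornene-2-carboxylate (50 mol %), K2CO3 (1.5 equiv), NMP, 70 °C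
Reagents that add atoms: none
Why: This is a Catellani-type Pd/norbornene relay with an epoxide as the alkylating agent, a reaction type with close precedent for ortho-substituted aryl iodides and terminal aliphatic epoxides, which are known to give 2-substituted 2,3-dihydrobenzofurans. Zerovalent palladium inserts into the C–I bond of 5; norbornene carbopalladation and C–H palladation at the only free ortho carbon (the future C6) give the aryl–norbornyl palladacycle, which is alkylated at the terminal CH2 of the strained epoxide (SN2-type oxidative addition to tetravalent palladium, then reductive elimination) to forge the C6–CH2 bond. β-Carbon elimination then expels norbornene, and the tethered alkoxide closes the temporary five-membered ring by C(aryl)–O reductive elimination at divalent palladium (ipso termination, formally a 5-exo closure onto the future C1). No new stereocentre is formed: the C–O bond of the epoxide stereocentre is never broken, so (R) is carried over. The step needs mono-ortho-alkylation and attack at the less hindered epoxide carbon; the C2 methoxy group blocks the second ortho position and supplies the ortho substituent that lets norbornene leave, and the SN2 character of the opening secures the terminal regiochemistry.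

Step 3
Reactants: 6 (2R)-5,7-dimethoxy-2-undecyl-2,3-dihydrobenzofuran
Product: 7 2-[(2R)-2-hydroxytridecyl]-6-methoxy-1,4-benzoquinone
Conditions: (NH4)2Ce(NO3)6 (2.5 equiv), MeCN/H2O, 0 °C
Reagents that add atoms: water, O
Why: Oxidative dealkylation of a para-dialkoxyarene to the p-quinone by tetravalent cerium: water attacks the two ipso carbons (C4 and C1), methanol leaves from C4 and the ring oxygen leaves from C1 as the side-chain hydroxyl, so the temporary ring opens with the C–O bond of the stereocentre untouched (retention), while the C2 methoxy group, not para to an oxygen, stays.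

Step 4
Reactants: 7 2-[(2R)-2-hydroxytridecyl]-6-methoxy-1,4-benzoquinone
Product: 8 (2R)-1-(5-methoxy-3,6-dioxocyclohexa-1,4-dien-1-yl)tridecan-2-yl acetate (cornudentanone)
Conditions: Ac2O, pyridine, CH2Cl2, 0 °C to rt
Reagents that add atoms: acetic anhydride, CC(=O)OC(C)=O
Why: Standard O-acetylation of a secondary alcohol, which installs the side-chain acetate and removes the hydroxyl as a hemiketal-forming and hydride-directing group before the reduction; the stereocentre is untouched.

Step 5
Reactants: 8 (2R)-1-(5-methoxy-3,6-dioxocyclohexa-1,4-dien-1-yl)tridecan-2-yl acetate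
Product: 10 (1S,4S)-6-[(2R)-2-acetoxytridecyl]-2-methoxycyclohexa-2,5-diene-1,4-diol, via lithium 4-oxocyclohexa-2,5-dien-1-olate 9 (not isolated)
Conditions: LiBH4 (1.1 equiv), THF, −78 to −40 °C; pH 7 phosphate buffer, 0 °C; chromatography on Et3N-deactivated silica
Reagents that add atoms: none
Why: Double 1,2-reduction of a substituted p-quinone by a complex hydride in an aprotic medium (known for substituted quinones): the first hydride should enter the more electrophilic C1=O (C4=O is a vinylogous ester), the resulting alkoxide 9 stays unprotonated as its borane adduct and so should not tautomerize to the hydroquinone, and this alkoxyborohydride should pass its hydride across the ring to C4=O on the face of the C1–O bond, which sets C1 and C4 trans; both trans ring diastereomers are expected, and the (1S,4S) isomer 10 is separated from its (1R,4R) diastereomer at this stage.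

Step 6
Reactants: 10 (1S,4S)-6-[(2R)-2-acetoxytridecyl]-2-methoxycyclohexa-2,5-diene-1,4-diol
Product: 11 (1S,4S)-6-[(2R)-2-acetoxytridecyl]-2-methoxycyclohexa-2,5-diene-1,4-diyl diacetate
Conditions: Ac2O, pyridine, DMAP (cat.), CH2Cl2, 0 °C
Reagents that add atoms: acetic anhydride, CC(=O)OC(C)=O
Why: DMAP-catalysed acyl transfer acetylates both ring hydroxyls, including the hindered one at C1, under basic conditions that avoid ionization of the bis-allylic C–O bonds; no stereocentre is touched.

Step 7
Reactants: 11 (1S,4S)-6-[(2R)-2-acetoxytridecyl]-2-methoxycyclohexa-2,5-diene-1,4-diyl diacetate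
Product: 12 (1S,4S)-6-[(2R)-2-acetoxytridecyl]-4-hydroxy-2-methoxycyclohexa-2,5-dien-1-yl acetate
Conditions: Candida antarctica lipase B (immobilized), pH 7 phosphate buffer/MTBE, 30 °C
Reagents that add atoms: none
Why: Lipase-catalysed hydrolysis of a secondary acetate under neutral conditions: only the C4 acetate, flanked by two unsubstituted vinylic CH groups, should fit the active site (the C1 acetate sits between two fully substituted carbons and the side-chain acetate carries two large groups), and by the empirical size rule for lipases the (4S)-acetate (small methoxy-bearing flank, large alkyl-bearing flank) is the fast-reacting one, so C4–OH is freed regioselectively and any residual (1R,4R) material is rejected; no stereocentre is formed.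

**Compound list**
1 | (R)-epichlorohydrin | ClC[C@H]1CO1 | starting material
2 | decylmagnesium bromide | CCCCCCCCCC[Mg]Br | starting material
3 | (R)-1-chlorotridecan-2-ol (formed in the flask; not isolated) | CCCCCCCCCCC[C@@H](O)CCl | intermediate
4 | (R)-1,2-epoxytridecane | CCCCCCCCCCC[C@@H]1CO1 | intermediate
5 | 1-iodo-2,4-dimethoxybenzene | COc1ccc(I)c(OC)c1 | starting material
6 | (2R)-5,7-dimethoxy-2-undecyl-2,3-dihydrobenzofuran | CCCCCCCCCCC[C@@H]1Cc2cc(OC)cc(OC)c2O1 | intermediate
7 | 2-[(2R)-2-hydroxytridecyl]-6-methoxy-1,4-benzoquinone | CCCCCCCCCCC[C@H](CC1=CC(=O)C=C(OC)C1=O)O | intermediate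
8 | (2R)-1-(5-methoxy-3,6-dioxocyclohexa-1,4-dien-1-yl)tridecan-2-yl acetate (cornudentanone) | CCCCCCCCCCC[C@H](CC1=CC(=O)C=C(OC)C1=O)OC(C)=O | intermediate
9 | lithium (1S)-6-[(2R)-2-acetoxytridecyl]-2-methoxy-4-oxocyclohexa-2,5-dien-1-olate (borane adduct in the flask; not isolated) | [Li+].CCCCCCCCCCC[C@H](CC1=CC(=O)C=C(OC)[C@H]1[O-])OC(C)=O | intermediate
10 | (1S,4S)-6-[(2R)-2-acetoxytridecyl]-2-methoxycyclohexa-2,5-diene-1,4-diol | CCCCCCCCCCC[C@H](CC1=C[C@H](O)C=C(OC)[C@H]1O)OC(C)=O | intermediate
11 | (1S,4S)-6-[(2R)-2-acetoxytridecyl]-2-methoxycyclohexa-2,5-diene-1,4-diyl diacetate | CCCCCCCCCCC[C@H](CC1=C[C@H](OC(C)=O)C=C(OC)[C@H]1OC(C)=O)OC(C)=O | intermediate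
12 | (1S,4S)-6-[(2R)-2-acetoxytridecyl]-4-hydroxy-2-methoxycyclohexa-2,5-dien-1-yl acetate | CCCCCCCCCCC[C@H](CC1=C[C@H](O)C=C(OC)[C@H]1OC(C)=O)OC(C)=O | target

**Step count and risks**
Total step count: 7. Longest linear sequence: 7 steps (1 → 4 → 6 → 7 → 8 → 10 → 11 → 12).

Steps most likely to fail, riskiest first:

Step 5. The half-reduced intermediate may be protonated or enolize and so rearomatize to the hydroquinone, or the second hydride may arrive without the intramolecular relay and erode the trans relationship. The fallback sets out from 4 and comes back at 11, and never passes through a ring carbonyl. Epoxide 4 would be opened by 3-methoxyphenylmagnesium bromide (CuI cat., THF) to give (2R)-1-(3-methoxyphenyl)tridecan-2-ol F1. Birch-type reductive 1,4-disilylation (Li, HMe2SiCl, THF; the hydroxyl is silylated as well) should place silicon on the ring carbons ortho and meta to the methoxy group, which are C1 and C4, trans to each other, to give (2R)-1-[trans-3,6-bis(dimethylsilyl)-5-methoxycyclohexa-1,4-dien-1-yl]tridecan-2-yl dimethylsilyl ether F2. Tamao–Fleming oxidation (H2O2, KF, KHCO3, THF/MeOH), which replaces C–Si by C–OH with retention, should give (1S,4S)-6-[(2R)-2-hydroxytridecyl]-2-methoxycyclohexa-2,5-diene-1,4-diol F3 beside its ring diastereomer. Peracetylation (Ac2O, pyridine, DMAP) then gives 11, and step 7 sorts the ring diastereomers as before.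

Step 7. The enzyme may fail to discriminate between the three acetates or between the two ring diastereomers, or acetic acid may be eliminated from the bis-allylic triacetate on the way. The fallback sets out from 10 (already freed of its ring diastereomer by chromatography) and comes back at 12. The unhindered C4 hydroxyl would be silylated selectively (Et3SiCl, imidazole, CH2Cl2, −40 °C) to give (1S,4S)-6-[(2R)-2-acetoxytridecyl]-2-methoxy-4-(triethylsilyloxy)cyclohexa-2,5-dien-1-ol F4. Acetylation of the remaining C1 hydroxyl (Ac2O, pyridine, DMAP) gives (1S,4S)-6-[(2R)-2-acetoxytridecyl]-2-methoxy-4-(triethylsilyloxy)cyclohexa-2,5-dien-1-yl acetate F5. Buffered Si–O cleavage (HF·pyridine, pyridine, THF, 0 °C) then gives 12.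

Step 3. Over-oxidation, or attack of water at the wrong ring carbons, may lead to ortho-quinone or ring-retained products instead of clean opening of the cyclic ether. The fallback sets out from 6 and comes back at 7. Anodic oxidation of 6 (Pt electrodes, KOH, MeOH, 0 °C) would dearomatize it to the quinone bisketal (2R)-5,5,7,7a-tetramethoxy-2-undecyl-2,3,5,7a-tetrahydrobenzofuran F6 (epimers at C7a). Mild aqueous acid (AcOH/H2O/THF) then hydrolyses both ketals, the cyclic one opening to release the side-chain hydroxyl, to give 7.

**Further compounds**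
F1 | step 5 | (2R)-1-(3-methoxyphenyl)tridecan-2-ol | CCCCCCCCCCC[C@H](Cc1cccc(OC)c1)O
F2 | step 5 | (2R)-1-[(3S,6S)-3,6-bis(dimethylsilyl)-5-methoxycyclohexa-1,4-dien-1-yl]tridecan-2-yl dimethylsilyl ether | CCCCCCCCCCC[C@H](CC1=C[C@H]([SiH](C)C)C=C(OC)[C@H]1[SiH](C)C)O[SiH](C)C
F3 | step 5 | (1S,4S)-6-[(2R)-2-hydroxytridecyl]-2-methoxycyclohexa-2,5-diene-1,4-diol | CCCCCCCCCCC[C@H](CC1=C[C@H](O)C=C(OC)[C@H]1O)O
F4 | step 7 | (1S,4S)-6-[(2R)-2-acetoxytridecyl]-2-methoxy-4-(triethylsilyloxy)cyclohexa-2,5-dien-1-ol | CCCCCCCCCCC[C@H](CC1=C[C@H](O[Si](CC)(CC)CC)C=C(OC)[C@H]1O)OC(C)=O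
F5 | step 7 | (1S,4S)-6-[(2R)-2-acetoxytridecyl]-2-methoxy-4-(triethylsilyloxy)cyclohexa-2,5-dien-1-yl acetate | CCCCCCCCCCC[C@H](CC1=C[C@H](O[Si](CC)(CC)CC)C=C(OC)[C@H]1OC(C)=O)OC(C)=O
F6 | step 3 | (2R)-5,5,7,7a-tetramethoxy-2-undecyl-2,3,5,7a-tetrahydrobenzofuran | CCCCCCCCCCC[C@@H]1CC2=CC(OC)(OC)C=C(OC)C2(OC)O1
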